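**Strategy.** The target is an acacetin–apigenin dimer joined by a C8–O–C4′ diaryl ether. Everything rests on cutting the C4–C4a bond of ring C in the 8-aryloxy flavone (flavone unit 1). A (Z)-β-aryloxycinnamic acid, whose enol-ether oxygen (future O1) already sits on the carbon next to the aryloxy-bearing C8, is closed by intramolecular Friedel–Crafts acylation. That oxygen has only one free ortho carbon (future C4a; the other is C8), so one operation forms the pyranone and fixes 8- versus 6-aryloxy regiochemistry. The precursor carries the diaryl ether, benzyl ethers at O5 and O7, and a methyl benzoate from which flavone unit 2 is grown afterwards.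

Key step: step 9

Remark: every hydroxyl that is free in the target travels as a benzyl ether (the 4′-methoxy group is the only methyl ether, so the end is a plain hydrogenolysis), the oxygen that becomes O1 is kept distinct from step 1 onward (free, then MOM) so no symmetric diol needs mono-protection, and acetophenone 15 is taken as a catalogue compound (otherwise one benzylation from 2,4,6-trihydroxyacetophenone).

Step 1
Reactants: 1 2,4,6-trihydroxybenzaldehyde
Product: 2 2,4-bis(benzyloxy)-6-hydroxybenzaldehyde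
Conditions: BnBr (2.1 equiv), K2CO3, DMF, 0 °C → rt
Reagents that add atoms: benzyl bromide, BrCc1ccccc1
Why: Williamson etherification in which the 4-OH and one ortho OH are alkylated, while the last ortho OH, hydrogen-bonded to the formyl oxygen and least acidic, should stay free at room temperature with two equivalents of bromide.

Step 2
Reactants: 2 2,4-bis(benzyloxy)-6-hydroxybenzaldehyde
Product: 3 2,4-bis(benzyloxy)-6-(methoxymethoxy)benzaldehyde
Conditions: NaH, DMF, 0 °C; MOMCl, 0 °C → rt
Reagents that add atoms: chloromethyl methyl ether, COCCl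
Why: Williamson-type O-alkylation of the fully deprotonated chelated phenol; the MOM acetal marks the oxygen that becomes O1 and is orthogonal to the benzyl ethers.

Step 3
Reactants: 3 2,4-bis(benzyloxy)-6-(methoxymethoxy)benzaldehyde
Product: 5 2,4-bis(benzyloxy)-6-(methoxymethoxy)phenol, via aryl formate 4 (not isolated)
Conditions: mCPBA, CH2Cl2, 0 °C → rt; aqueous Na2S2O3/NaHCO3 wash; crude, K2CO3 (cat.), MeOH, rt, under argon
Reagents that add atoms: meta-chloroperoxybenzoic acid, OOC(=O)c1cccc(Cl)c1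
Why: Dakin-type Baeyer–Villiger oxidation in which the very electron-rich aryl group migrates to give the formate, which mild methanolysis cleaves to the phenol without touching the MOM or benzyl ethers.

Step 4
Reactants: 5 2,4-bis(benzyloxy)-6-(methoxymethoxy)phenol; 6 methyl 4-fluorobenzoate
Product: 7 methyl 4-[2,4-bis(benzyloxy)-6-(methoxymethoxy)phenoxy]benzoate
Conditions: Cs2CO3, DMSO, 100 °C, argon
Reagents that add atoms: none
Why: Nucleophilic aromatic substitution (addition–elimination through a Meisenheimer complex) of fluoride para to the ester by the electron-rich phenoxide; with no other free hydroxyl present, the aryl group can only land on the oxygen destined for C8.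

Step 5
Reactants: 7 methyl 4-[2,4-bis(benzyloxy)-6-(methoxymethoxy)phenoxy]benzoate
Product: 8 methyl 4-[2,4-bis(benzyloxy)-6-hydroxyphenoxy]benzoate
Conditions: HCl (cat.), MeOH–THF, 40 °C
Reagents that add atoms: none
Why: Acid-catalysed acetal methanolysis removes only the MOM group; the benzyl ethers and diaryl ether are stable and transesterification of the methyl ester in methanol is degenerate.

Step 6
Reactants: 9 3-(4-methoxyphenyl)prop-2-ynoic acid
Product: 10 tert-butyl 3-(4-methoxyphenyl)prop-2-ynoate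
Conditions: tert-butyl 2,2,2-trichloroacetimidate, BF3·OEt2 (cat.), CH2Cl2–cyclohexane, rt
Reagents that add atoms: tert-butyl 2,2,2-trichloroacetimidate, CC(C)(C)OC(=N)C(Cl)(Cl)Cl
Why: Acid-catalysed tert-butyl transfer from a trichloroacetimidate to the carboxylic acid, mild enough for an arylpropiolic acid that would decarboxylate under heat or strong base.

Step 7
Reactants: 8 methyl 4-[2,4-bis(benzyloxy)-6-hydroxyphenoxy]benzoate; 10 tert-butyl 3-(4-methoxyphenyl)prop-2-ynoate
Product: 11 tert-butyl (2Z)-3-{3,5-bis(benzyloxy)-2-[4-(methoxycarbonyl)phenoxy]phenoxy}-3-(4-methoxyphenyl)prop-2-enoate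
Conditions: Cs2CO3 (0.3 equiv), DMF, 60 °C
Reagents that add atoms: none
Why: Base-catalysed oxa-Michael addition of the phenoxide to the ynoate, in which anti addition should favour the Z enol ether and the single free hydroxyl of 8 guarantees that the acrylate sits on the future O1.

Step 8
Reactants: 11 tert-butyl (2Z)-3-{3,5-bis(benzyloxy)-2-[4-(methoxycarbonyl)phenoxy]phenoxy}-3-(4-methoxyphenyl)prop-2-enoate
Product: 12 (2Z)-3-{3,5-bis(benzyloxy)-2-[4-(methoxycarbonyl)phenoxy]phenoxy}-3-(4-methoxyphenyl)prop-2-enoic acid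
Conditions: TFA–CH2Cl2 (1:4), 0 °C → rt
Reagents that add atoms: none
Why: Acidolysis of the tert-butyl ester with loss of 2-methylpropene; the methyl ester, benzyl ethers and vinylogous carbonate should survive brief anhydrous TFA.

Step 9
Reactants: 12 (2Z)-3-{3,5-bis(benzyloxy)-2-[4-(methoxycarbonyl)phenoxy]phenoxy}-3-(4-methoxyphenyl)prop-2-enoic acid
Product: 14 methyl 4-{[5,7-bis(benzyloxy)-2-(4-methoxyphenyl)-4-oxo-4H-chromen-8-yl]oxy}benzoate, via mixed trifluoroacetic anhydride 13 (not isolated)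
Conditions: (CF3CO)2O (3 equiv), CH2Cl2 (dilute), 0 °C → rt; NaHCO3 quench
Reagents that add atoms: none
Why: The acid is converted to mixed anhydride 13, which ionises to an acylium ion stabilised through the enol-ether oxygen and the anisyl group; this cation attacks the ring carbon ortho to the enol-ether oxygen (future C4a), forming C4–C4a, and proton loss restores the arene. The closest known reaction type is the Friedel–Crafts cycloacylation of β-aryloxycinnamic acids (phenol–arylpropiolate adducts) to flavones. Ring C closes as a six-membered ring by intramolecular electrophilic aromatic substitution at an unsubstituted ortho carbon, giving a fused (not spiro) cationic intermediate. No stereocentre is formed, and the alkene geometry is not critical because the Cα–Cβ bond of the acylium ion has single-bond character, so any E isomer should funnel through the same cation. The selectivity needed is regiochemical (8-aryloxy, not 6-aryloxy) and is secured before the ring closes: O1 sits on the carbon next to the aryloxy-bearing C8, its only free ortho carbon is activated by O1, the ortho C5 benzyloxy and the para C7 benzyloxy groups, and neither the ester-deactivated benzoate ring nor the anisyl ring (attack meta to its methoxy, five-membered closure) can compete.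

Step 10
Reactants: 14 methyl 4-{[5,7-bis(benzyloxy)-2-(4-methoxyphenyl)-4-oxo-4H-chromen-8-yl]oxy}benzoate; 15 1-[2,4-bis(benzyloxy)-6-hydroxyphenyl]ethan-1-one
Product: 17 5,7-bis(benzyloxy)-8-{4-[5,7-bis(benzyloxy)-4-oxo-4H-chromen-2-yl]phenoxy}-2-(4-methoxyphenyl)-4H-chromen-4-one, via diketone 16 (not isolated)
Conditions: 15 (2 equiv), LiN(SiMe3)2 (5 equiv), THF, −78 °C → rt; 1 M HCl quench; crude, TsOH·H2O (cat.), toluene, 80 °C
Reagents that add atoms: none
Why: Crossed Claisen condensation of the dilithium phenoxide–enolate of 15 with the aryl methyl ester gives the 1,3-diketone, whose ortho hydroxyl then adds to the distal ketone and loses water under acid catalysis (cyclodehydration) to close the second pyranone; flavone unit 1 offers no competing acidic site.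

Step 11
Reactants: 17 5,7-bis(benzyloxy)-8-{4-[5,7-bis(benzyloxy)-4-oxo-4H-chromen-2-yl]phenoxy}-2-(4-methoxyphenyl)-4H-chromen-4-one
Product: 18 8-[4-(5,7-dihydroxy-4-oxo-4H-chromen-2-yl)phenoxy]-5,7-dihydroxy-2-(4-methoxyphenyl)-4H-chromen-4-one
Conditions: H2 (1 atm), 10% Pd/C, THF–MeOH, rt
Reagents that add atoms: none
Why: Hydrogenolysis of the four benzylic C–O bonds over palladium on carbon; the aryl methyl ether, the diaryl ether and the pyranone C2=C3 bonds should not be reduced under these mild conditions.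

**Compound list**

1 | 2,4,6-trihydroxybenzaldehyde | O=Cc1c(O)cc(O)cc1O | starting material
2 | 2,4-bis(benzyloxy)-6-hydroxybenzaldehyde | O=Cc1c(O)cc(OCc2ccccc2)cc1OCc1ccccc1 | intermediate
3 | 2,4-bis(benzyloxy)-6-(methoxymethoxy)benzaldehyde | O=Cc1c(OCOC)cc(OCc2ccccc2)cc1OCc1ccccc1 | intermediate
4 | 2,4-bis(benzyloxy)-6-(methoxymethoxy)phenyl formate | O=COc1c(OCOC)cc(OCc2ccccc2)cc1OCc1ccccc1 | intermediate
5 | 2,4-bis(benzyloxy)-6-(methoxymethoxy)phenol | Oc1c(OCOC)cc(OCc2ccccc2)cc1OCc1ccccc1 | intermediate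
6 | methyl 4-fluorobenzoate | COC(=O)c1ccc(F)cc1 | starting material
7 | methyl 4-[2,4-bis(benzyloxy)-6-(methoxymethoxy)phenoxy]benzoate | COC(=O)c1ccc(Oc2c(OCOC)cc(OCc3ccccc3)cc2OCc2ccccc2)cc1 | intermediate
8 | methyl 4-[2,4-bis(benzyloxy)-6-hydroxyphenoxy]benzoate | COC(=O)c1ccc(Oc2c(O)cc(OCc3ccccc3)cc2OCc2ccccc2)cc1 | intermediate
9 | 3-(4-methoxyphenyl)prop-2-ynoic acid | COc1ccc(C#CC(=O)O)cc1 | starting material
10 | tert-butyl 3-(4-methoxyphenyl)prop-2-ynoate | COc1ccc(C#CC(=O)OC(C)(C)C)cc1 | intermediate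
11 | tert-butyl (2Z)-3-{3,5-bis(benzyloxy)-2-[4-(methoxycarbonyl)phenoxy]phenoxy}-3-(4-methoxyphenyl)prop-2-enoate | CC(C)(C)OC(=O)/C=C(/c1ccc(OC)cc1)Oc1cc(OCc2ccccc2)cc(OCc2ccccc2)c1Oc1ccc(C(=O)OC)cc1 | intermediate
12 | (2Z)-3-{3,5-bis(benzyloxy)-2-[4-(methoxycarbonyl)phenoxy]phenoxy}-3-(4-methoxyphenyl)prop-2-enoic acid | OC(=O)/C=C(/c1ccc(OC)cc1)Oc1cc(OCc2ccccc2)cc(OCc2ccccc2)c1Oc1ccc(C(=O)OC)cc1 | intermediate
13 | (2Z)-3-{3,5-bis(benzyloxy)-2-[4-(methoxycarbonyl)phenoxy]phenoxy}-3-(4-methoxyphenyl)prop-2-enoic trifluoroacetic anhydride | O=C(OC(=O)C(F)(F)F)/C=C(/c1ccc(OC)cc1)Oc1cc(OCc2ccccc2)cc(OCc2ccccc2)c1Oc1ccc(C(=O)OC)cc1 | intermediate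
14 | methyl 4-{[5,7-bis(benzyloxy)-2-(4-methoxyphenyl)-4-oxo-4H-chromen-8-yl]oxy}benzoate | COC(=O)c1ccc(Oc2c(OCc3ccccc3)cc(OCc3ccccc3)c3c(=O)cc(-c4ccc(OC)cc4)oc23)cc1 | intermediate
15 | 1-[2,4-bis(benzyloxy)-6-hydroxyphenyl]ethan-1-one | CC(=O)c1c(O)cc(OCc2ccccc2)cc1OCc1ccccc1 | starting material
16 | 1-[2,4-bis(benzyloxy)-6-hydroxyphenyl]-3-(4-{[5,7-bis(benzyloxy)-2-(4-methoxyphenyl)-4-oxo-4H-chromen-8-yl]oxy}phenyl)propane-1,3-dione | O=C(CC(=O)c1ccc(Oc2c(OCc3ccccc3)cc(OCc3ccccc3)c3c(=O)cc(-c4ccc(OC)cc4)oc23)cc1)c1c(O)cc(OCc2ccccc2)cc1OCc1ccccc1 | intermediate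
17 | 5,7-bis(benzyloxy)-8-{4-[5,7-bis(benzyloxy)-4-oxo-4H-chromen-2-yl]phenoxy}-2-(4-methoxyphenyl)-4H-chromen-4-one | COc1ccc(-c2cc(=O)c3c(OCc4ccccc4)cc(OCc4ccccc4)c(Oc4ccc(-c5cc(=O)c6c(OCc7ccccc7)cc(OCc7ccccc7)cc6o5)cc4)c3o2)cc1 | intermediate
18 | 8-[4-(5,7-dihydroxy-4-oxo-4H-chromen-2-yl)phenoxy]-5,7-dihydroxy-2-(4-methoxyphenyl)-4H-chromen-4-one | COc1ccc(-c2cc(=O)c3c(O)cc(O)c(Oc4ccc(-c5cc(=O)c6c(O)cc(O)cc6o5)cc4)c3o2)cc1 | target

**Step count.** Total: 11 steps. Longest linear sequence: 10 steps (steps 1–5, then 7–11; step 6 is a one-step side branch).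

**Steps most likely to fail**

Step 9 (key step). The cyclisation may be undercut by intermolecular acylation or trifluoroacetylation at the other free ring carbon (future C6), by acid-promoted loss or O-to-C migration of benzyl groups, or by slow ionisation of the push–pull mixed anhydride. The fallback sets out from phenol 8 and closes ring C at the O1–C2 bond instead.
- MgCl2-mediated ortho-formylation (MgCl2, Et3N, paraformaldehyde, MeCN, reflux) should place a formyl group on the only free carbon ortho to the hydroxyl, giving methyl 4-[4,6-bis(benzyloxy)-3-formyl-2-hydroxyphenoxy]benzoate F1.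
- Addition of lithium (4-methoxyphenyl)acetylide (from 4-ethynylanisole and n-BuLi, THF, −78 °C, at which the aldehyde reacts ahead of the methyl ester) should give the racemic propargylic alcohol methyl 4-{4,6-bis(benzyloxy)-2-hydroxy-3-[1-hydroxy-3-(4-methoxyphenyl)prop-2-yn-1-yl]phenoxy}benzoate F2, whose stereocentre is erased in the next operation.
- MnO2 oxidation in CH2Cl2 should give the ynone methyl 4-{4,6-bis(benzyloxy)-2-hydroxy-3-[3-(4-methoxyphenyl)prop-2-ynoyl]phenoxy}benzoate F3.
- Amine-mediated 6-endo-dig oxa-Michael cyclisation (Et2NH, EtOH, rt) returns to the route at 14.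

The single free hydroxyl again fixes the ring oxygen next to the aryloxy carbon.

Step 7. The conjugate addition may be sluggish on the donor-substituted ynoate, may give an E/Z mixture, or on prolonged heating may allow base-mediated oxygen-to-oxygen aryl migration (Smiles rearrangement) in the phenoxide. The fallback sets out from 8 and uses a far more electrophilic acceptor at room temperature.
- 3-(4-Methoxyphenyl)prop-2-ynal F4 is prepared from 4-ethynylanisole (n-BuLi, then DMF, THF, −78 °C).
- DABCO-catalysed conjugate addition of 8 in CH2Cl2 at rt should give methyl 4-[2,4-bis(benzyloxy)-6-{[(1Z)-1-(4-methoxyphenyl)-3-oxoprop-1-en-1-yl]oxy}phenoxy]benzoate F5.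
- Pinnick oxidation (NaClO2, NaH2PO4, 2-methyl-2-butene, t-BuOH–H2O) converts the enal to the acid and comes back to the route at 12, bypassing 10, 11 and step 8.

Step 10. The hindered enolate may acylate incompletely on the electron-rich aryl ester, or may attack the pyranone of flavone unit 1. The fallback sets out from 14 and replaces the intermolecular C-acylation by an intramolecular acyl transfer.
- Saponification (LiOH, THF–H2O, rt) should give 4-{[5,7-bis(benzyloxy)-2-(4-methoxyphenyl)-4-oxo-4H-chromen-8-yl]oxy}benzoic acid F6.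
- Steglich esterification with 15 (EDC·HCl, DMAP, CH2Cl2) should give 2-acetyl-3,5-bis(benzyloxy)phenyl 4-{[5,7-bis(benzyloxy)-2-(4-methoxyphenyl)-4-oxo-4H-chromen-8-yl]oxy}benzoate F7.
- Baker–Venkataraman rearrangement (KOH, pyridine, 50 °C) gives diketone 16, and the same TsOH cyclodehydration comes back to the route at 17.

**Further compounds**

F1 | step 9 | methyl 4-[4,6-bis(benzyloxy)-3-formyl-2-hydroxyphenoxy]benzoate | COC(=O)c1ccc(Oc2c(O)c(C=O)c(OCc3ccccc3)cc2OCc2ccccc2)cc1
F2 | step 9 | methyl 4-{4,6-bis(benzyloxy)-2-hydroxy-3-[1-hydroxy-3-(4-methoxyphenyl)prop-2-yn-1-yl]phenoxy}benzoate (racemic) | COC(=O)c1ccc(Oc2c(O)c(C(O)C#Cc3ccc(OC)cc3)c(OCc3ccccc3)cc2OCc2ccccc2)cc1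
F3 | step 9 | methyl 4-{4,6-bis(benzyloxy)-2-hydroxy-3-[3-(4-methoxyphenyl)prop-2-ynoyl]phenoxy}benzoate | COC(=O)c1ccc(Oc2c(O)c(C(=O)C#Cc3ccc(OC)cc3)c(OCc3ccccc3)cc2OCc2ccccc2)cc1
F4 | step 7 | 3-(4-methoxyphenyl)prop-2-ynal | COc1ccc(C#CC=O)cc1
F5 | step 7 | methyl 4-[2,4-bis(benzyloxy)-6-{[(1Z)-1-(4-methoxyphenyl)-3-oxoprop-1-en-1-yl]oxy}phenoxy]benzoate | O=C/C=C(/c1ccc(OC)cc1)Oc1cc(OCc2ccccc2)cc(OCc2ccccc2)c1Oc1ccc(C(=O)OC)cc1
F6 | step 10 | 4-{[5,7-bis(benzyloxy)-2-(4-methoxyphenyl)-4-oxo-4H-chromen-8-yl]oxy}benzoic acid | OC(=O)c1ccc(Oc2c(OCc3ccccc3)cc(OCc3ccccc3)c3c(=O)cc(-c4ccc(OC)cc4)oc23)cc1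
F7 | step 10 | 2-acetyl-3,5-bis(benzyloxy)phenyl 4-{[5,7-bis(benzyloxy)-2-(4-methoxyphenyl)-4-oxo-4H-chromen-8-yl]oxy}benzoate | CC(=O)c1c(OC(=O)c2ccc(Oc3c(OCc4ccccc4)cc(OCc4ccccc4)c4c(=O)cc(-c5ccc(OC)cc5)oc34)cc2)cc(OCc2ccccc2)cc1OCc1ccccc1
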